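## Analysis of the target

Target 29 is a 3-hydroxyisoflavanone: a chroman-4-one (rings A and C) whose C3 carries both a hydroxyl group and ring B. Ring A has the substituent sequence C5–OH (hydrogen-bonded to the C4 ketone), C6–prenyl, C7–OH, C8–H. Ring B carries 2'-OMe, 3'-prenyl and 4'-OH. The only stereocentre is C3, configuration (R): a fully substituted carbinol that is α to the ketone and benzylic to an electron-rich arene, with no neighbouring stereocentre to relay from. The sensitive groups are the two prenyl chains, each next to a phenol (acid closes them to chromans), and the tertiary benzylic α-ketol (acid can ionise it and dehydrate toward the isoflavone; base can trigger α-ketol rearrangement or ring opening). Two problems make the synthesis hard: placing the ring A prenyl at C6 and not C8 on a phloroglucinol-type ring, and making the quaternary C3 carbinol as one enantiomer. The strategy rests on the order C5 (OH), C6 (alkyl), C7 (oxygen), C8 (H) on ring A. This is the pattern a vinylketene and a siloxyalkyne deliver, so ring A can be grown onto a finished ring C that already holds C3.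

## Retrosynthetic reasoning

**29 back to 27.** The last operations are removals of protecting groups only. The O7 silyl ether of 28 is taken off with buffered fluoride; 28 comes from 27 by mild acid, which frees O4' and O3. Acid is used while O7 is still silylated, so the more nucleophilic ring A oxygen cannot add to the C6 prenyl group, and the target is finally released from a near-neutral medium.

**27 to 17 and 22 (key disconnection).** Ring A is cut at C5–C6, C7–C8 and C4a–C5. This removes the whole aromatic ring and leaves diazoketone 17, which holds ring C, O1, C3 and ring B, and siloxyalkyne 22, which holds C6, C7 and the prenyl group. Cutting here sidesteps any electrophilic prenylation of a phloroglucinol. The forward reaction has to generate a vinylketene from 17 by a photochemical Wolff rearrangement, add 22 with the right polarity, and aromatise by ring opening and electrocyclisation.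

**22 to 18.** The alkyne is taken back to ester 19 by a one-carbon ester homologation in which the ester carbonyl carbon becomes the oxygen-bearing alkyne carbon. Ester 19 comes from acid 18, so the prenyl group is bought and not made.

**17 to 13.** The diazoacetyl group is traced to carboxylic acid 15 through acid chloride 16. Acid 15 comes from ester 14, and 14 from tertiary alcohol 13 by O-silylation. These steps form no skeletal bond and only prepare the C2 substituent of the pyranone for the Wolff rearrangement.

**13 to 10 and 11.** The dihydropyranone is cut at the ring O–CH2 bond and at the C–C bond between the ketone methyl carbon and an oxalyl carbon. This gives epoxy methyl ketone 10 and oxalate 11. The gain is that one condensation brings in C4a, C8a and the carboxyl carbon, and the epoxide supplies both the ring CH2–O bond and the tertiary C3 oxygen. The forward step must open the epoxide at its CH2 carbon only, so the quaternary centre keeps its configuration.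

**10 to 8.** The ketone is taken back to epoxy alcohol 9 and this to allylic alcohol 8. The secondary carbinol of 8 is a temporary stereocentre: it directs a matched, catalyst-controlled epoxidation onto one face of the 1,1-disubstituted alkene and is then oxidised away. This is chosen over dihydroxylation or peracid chemistry because a hydroxyl-directed epoxidation ignores the prenyl double bond.

**8 to 5 and 6.** The aryl–alkene bond is cut. Aryl Grignard reagent 7, made from bromide 5, adds across the triple bond of enantiopure alkynol 6 with the aryl group at the internal carbon. The carbinol centre of 6 is bought and never touched.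

**5 to 1.** The ring B prenyl group is attached by metalation of 2 at the carbon between its two oxygens and allylation with 3. Compound 2 is the acetal of phenol 1, which already has the bromine ortho to the methoxy group and para to the phenol oxygen, so ring B needs no regioselective aromatic substitution.

## Alternatives that were turned down

**Alternative 1:** Both prenyl groups are disconnected at their aryl–CH2 bonds (C6–CH2 and C3'–CH2) and traced to 1,1-dimethylallyl groups on O5 and O2'. The forward key step heats the bis-ether A2 so that two ortho-Claisen rearrangements deliver A1; no ring closes.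
- For it: each ether oxygen has a single free ortho position, so C6 versus C8 is decided without any selectivity question, and both prenyl groups arrive in one thermal operation. On this point it is as strong as or stronger than the chosen strategy, and it needs no photochemistry.
- Against it: A2 already contains the whole isoflavanone and the C3 carbinol, so the two real problems (skeleton and stereocentre) are left unsolved. Tertiary allylic ethers must be made on the chelated O5 and the hindered O2'. The rearrangement heats a tertiary benzylic α-ketol. A1 then needs methylation of O2' alone, in base, next to the free 5-OH and 3-OH.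
- Comparison: the chosen strategy builds ring A and places its prenyl group in the same step, carries the 2'-methyl ether from the first compound, and ends with no selective alkylation.

**Alternative 2:** The C3–C4 bond is cut, giving keto aldehyde A4, an aryl ketone on ring B linked through O1–CH2 to a ring A benzaldehyde. In the forward step a chiral N-heterocyclic carbene turns the aldehyde carbon into an acyl anion equivalent that adds to the ketone, closing ring C and creating C3 in A3.
- For it: the stereocentre and ring C are made together in one catalytic step from two fragments of similar size. This is stronger than the chosen strategy, where C3 is set early by a two-step relay and carried through ten further steps.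
- Against it: the aldehyde of A4 sits between two ortho oxygens on a very electron-rich ring, and the ketone is an ortho-substituted, electron-rich aryl ketone. Both slow carbene addition and the carbonyl addition, and the enantioselectivity of so hindered a pair is not assured. The fully substituted ring A aldehyde still needs the 6- versus 8-prenyl question solved by classical arene chemistry.
- Comparison: the chosen strategy fixes the ring A pattern by construction, and its stereocentre comes from a purchased carbinol and a matched directed epoxidation whose outcome is predictable.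

**Alternative 3:** O1–C8a and C4–C4a are cut. Ring A comes from silyl triflate A6 and ring B with C2, C3 and C4 from hydroxy ester A7. In the forward step a fluoride source releases the aryne from A6, the primary alkoxide of A7 adds at the aryne carbon remote from the flanking acetal oxygen, and the resulting aryl anion attacks the ester, closing ring C to A5.
- For it: it is the most convergent plan, joining two complete halves and forming two bonds in one step. On convergence it is stronger than the linear chosen route.
- Against it: the aryl anion is quenched by proton transfer from the alcohol faster than a hindered anion can attack an α,α-disubstituted ester, which would give an open aryl ether. A6 is a hexasubstituted benzene that needs its own long, regiocontrolled synthesis. A7 needs the same quaternary carbinol made anyway. A5 carries four acetals, one on the tertiary oxygen, to be removed with acid at the end.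
- Comparison: the chosen strategy needs no polysubstituted arene precursor for ring A, leaves C5–OH free and O7 differentiated directly, and ends with mild deprotections.

Key step: step 12

Remark: the C3 oxygen is carried as a triethylsilyl ether in place of an acetal, because a tertiary carbinol is silylated more readily than it is alkylated and is freed again without strong acid; 1, 3, 6, 11 and 18 are taken as purchased.
In the names below, Ar stands for 2-methoxy-4-(methoxymethoxy)-3-(3-methylbut-2-en-1-yl)phenyl and prenyl for 3-methylbut-2-en-1-yl.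

## Route

Step 1
Reactants: 1 4-bromo-3-methoxyphenol
Product: 2 1-bromo-2-methoxy-4-(methoxymethoxy)benzene
Conditions: MOMCl, iPr2NEt, CH2Cl2, 0 °C → rt
Reagents that add atoms: chloromethyl methyl ether, COCCl
Why: O-alkylation of the phenol to its methoxymethyl acetal; the acetal oxygen is the ortho-directing group for step 2 and withstands all the basic and organometallic steps that follow.

Step 2
Reactants: 2 1-bromo-2-methoxy-4-(methoxymethoxy)benzene; 3 prenyl bromide
Product: 5 1-bromo-2-methoxy-4-(methoxymethoxy)-3-prenylbenzene, via aryllithium 4 (not isolated)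
Conditions: lithium 2,2,6,6-tetramethylpiperidide, THF, −78 °C; then CuI (10 mol %), 3, −78 → 0 °C
Reagents that add atoms: none
Why: Directed ortho-metalation: the hydrogen flanked by the methoxy and acetal oxygens is the most acidic and is removed by the amide base, which does not exchange the bromide; copper-catalysed allylation of 4 at the primary carbon of 3 gives the linear prenyl group.

Step 3
Reactants: 5 1-bromo-2-methoxy-4-(methoxymethoxy)-3-prenylbenzene; 6 (S)-but-3-yn-2-ol
Product: 8 (2S)-3-Ar-but-3-en-2-ol, via aryl Grignard reagent 7 (not isolated)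
Conditions: Mg, LiCl, THF, rt; 6 premixed with iPrMgCl (1.0 equiv), THF, 0 °C; combine, CuI (10 mol %), 0 → 45 °C; aq NH4Cl
Reagents that add atoms: none
Why: Magnesium insertion gives 7, and the magnesium alkoxide of 6 (made with iPrMgCl so that no aryl reagent is spent on the OH) undergoes copper-catalysed anti-carbomagnesiation; the aryl group goes to the internal alkyne carbon because magnesium ends in a five-membered alkoxide chelate at the terminal carbon, and the carbinol centre of 6 is not involved and stays (S).

Step 4
Reactants: 8 (2S)-3-Ar-but-3-en-2-ol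
Product: 9 (1S)-1-[(2R)-2-Ar-oxiran-2-yl]ethan-1-ol
Conditions: Ti(OiPr)4 (15 mol %), L-(+)-diisopropyl tartrate (18 mol %), tBuOOH, 4 Å molecular sieves, CH2Cl2, −20 °C; non-acidic work-up
Reagents that add atoms: tert-butyl hydroperoxide, CC(C)(C)OO
Why: Sharpless asymmetric epoxidation in its matched mode: with the L-(+)-tartrate the (S)-carbinol is the fast-reacting enantiomer and is epoxidised on the face anti to its methyl group to give the erythro epoxy alcohol, which sets the quaternary centre as (R); the prenyl double bond is not an allylic alcohol and is left alone.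

Step 5
Reactants: 9 (1S)-1-[(2R)-2-Ar-oxiran-2-yl]ethan-1-ol
Product: 10 1-[(2R)-2-Ar-oxiran-2-yl]ethan-1-one
Conditions: Dess–Martin periodinane, NaHCO3, CH2Cl2, 0 °C → rt
Reagents that add atoms: none
Why: Dess–Martin oxidation of the secondary alcohol under buffered conditions; the relay carbinol is erased, the quaternary epoxide carbon has no α-hydrogen and cannot epimerise, and the new acyl group makes the benzylic epoxide less prone to ionise.

Step 6
Reactants: 10 1-[(2R)-2-Ar-oxiran-2-yl]ethan-1-one; 11 diethyl oxalate
Product: 13 ethyl (5R)-5-Ar-5-hydroxy-4-oxo-5,6-dihydro-4H-pyran-2-carboxylate, via diketo ester enolate 12 (not isolated)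
Conditions: LiN(SiMe3)2 (1.1 equiv), THF, −78 °C; 11, −78 → 0 °C; then 45 °C; aq NH4Cl
Reagents that add atoms: none
Why: Claisen condensation at the only enolisable position of 10 with the non-enolisable oxalate gives 12, whose enolate oxygen then opens the epoxide at the unhindered CH2 carbon (6-endo attack, the counterpart of the flavanonol closure in Algar–Flynn–Oyamada chemistry); only the CH2–O bond breaks, so the quaternary centre keeps its configuration and becomes C5 (R) of the pyranone.

Step 7
Reactants: 13 ethyl (5R)-5-Ar-5-hydroxy-4-oxo-5,6-dihydro-4H-pyran-2-carboxylate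
Product: 14 ethyl (5R)-5-Ar-4-oxo-5-[(triethylsilyl)oxy]-5,6-dihydro-4H-pyran-2-carboxylate
Conditions: Et3SiOTf, 2,6-lutidine, CH2Cl2, −78 → 0 °C
Reagents that add atoms: triethylsilyl trifluoromethanesulfonate, CC[Si](CC)(CC)OS(=O)(=O)C(F)(F)F
Why: Silylation of a hindered tertiary alcohol with a silyl triflate and a non-nucleophilic base; it blocks the α-ketol against base-induced rearrangement and against reaction with the acid chloride and ketene of later steps.

Step 8
Reactants: 14 ethyl (5R)-5-Ar-4-oxo-5-[(triethylsilyl)oxy]-5,6-dihydro-4H-pyran-2-carboxylate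
Product: 15 (5R)-5-Ar-4-oxo-5-[(triethylsilyl)oxy]-5,6-dihydro-4H-pyran-2-carboxylic acid
Conditions: LiOH (1.5 equiv), THF/H2O, 0 °C; then 0.5 M HCl to pH 3, 0 °C
Reagents that add atoms: lithium hydroxide, [Li+].[OH-]
Why: Saponification of an ester activated by the α-alkoxy enone; low temperature and a brief cold acidification spare the tertiary silyl ether, the aryl acetal and the vinylogous ester ring.

Step 9
Reactants: 15 (5R)-5-Ar-4-oxo-5-[(triethylsilyl)oxy]-5,6-dihydro-4H-pyran-2-carboxylic acid
Product: 17 (5R)-5-Ar-2-(diazoacetyl)-5-[(triethylsilyl)oxy]-5,6-dihydro-4H-pyran-4-one, via acid chloride 16 (not isolated)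
Conditions: 1-chloro-N,N,2-trimethylprop-1-en-1-amine, CH2Cl2, 0 °C → rt; then Me3SiCHN2, THF/MeCN, 0 °C
Reagents that add atoms: (trimethylsilyl)diazomethane, C[Si](C)(C)C=[N+]=[N-]
Why: The chloroenamine makes the acid chloride without releasing HCl, so acetal and silyl ether survive; acylation of the silyl diazomethane with loss of the silyl group (the first stage of an Arndt–Eistert sequence) gives the diazomethyl ketone.

Step 10
Reactants: 18 4-methylpent-3-enoic acid
Product: 19 methyl 4-methylpent-3-enoate
Conditions: MeI, K2CO3, DMF, rt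
Reagents that add atoms: iodomethane, CI
Why: Carboxylate O-alkylation under mild base, which avoids the acid-promoted lactonisation or double-bond migration a Fischer esterification could cause.

Step 11
Reactants: 19 methyl 4-methylpent-3-enoate
Product: 22 triisopropyl[(5-methylhex-4-en-1-yn-1-yl)oxy]silane, via dibromomethyl ketone enolate 20 (not isolated), via lithium ynolate 21 (not isolated)
Conditions: CH2Br2, lithium 2,2,6,6-tetramethylpiperidide, THF, −78 °C; n-BuLi, −78 → 0 °C; iPr3SiCl, 0 °C → rt
Reagents that add atoms: dibromomethane, BrCBr; chlorotriisopropylsilane, CC(C)[Si](Cl)(C(C)C)C(C)C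
Why: Kowalski ester homologation: dibromomethyllithium adds to the ester, the enolate of 20 undergoes bromine–lithium exchange and 1,2-shift of the prenyl-bearing carbon to ynolate 21, and the bulky chlorosilane captures 21 on oxygen to give a stable siloxyalkyne.

Step 12
Reactants: 17 (5R)-5-Ar-2-(diazoacetyl)-5-[(triethylsilyl)oxy]-5,6-dihydro-4H-pyran-4-one; 22 triisopropyl[(5-methylhex-4-en-1-yn-1-yl)oxy]silane
Product: 27 (3R)-3-Ar-5-hydroxy-6-prenyl-3-[(triethylsilyl)oxy]-7-[(triisopropylsilyl)oxy]-2,3-dihydro-4H-chromen-4-one, via vinylketene 23 (not isolated), via vinylcyclobutenone 24 (not isolated), via dienylketene 25 (not isolated), via cyclohexadienone 26 (not isolated)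
Conditions: 22 (1.5 equiv), ClCH2CH2Cl, hν (254 nm, low-pressure Hg lamp), rt; then 80 °C
Reagents that add atoms: none
Why: Light expels N2 from 17 and the ring carbon that becomes C8a migrates (Wolff rearrangement) to give vinylketene 23, whose vinyl part is the enol-ether double bond of ring C. The nucleophilic, prenyl-bearing carbon of 22 attacks the ketene carbonyl carbon and the siloxy carbon bonds to the ketene α-carbon, a (2+2) cycloaddition that forms C5–C6 and C7–C8 in 24. On heating, 24 opens by a four-electron conrotatory electrocyclic reaction to dienylketene 25, which closes ring A by a six-electron disrotatory electrocyclisation (C4a–C5) to 26 and tautomerises to the chelated C5 phenol 27. The closest known reaction is the Danheiser benzannulation in its photochemical Wolff variant with trialkylsiloxyalkynes. No stereocentre is formed; C3 is a silyl-protected spectator with no α-hydrogen, remote from the reacting π system. The selectivity needed is the orientation of the ketene–alkyne cycloaddition, and the polarisation of the ynol ether secures it, so prenyl ends at C6 and the silyloxy group at C7. An 8-prenyl isomer cannot form because O1 and C8a are already in place, and the ynol ether in excess outcompetes the isolated prenyl double bond of ring B as ketene partner.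

Step 13
Reactants: 27 (3R)-3-Ar-5-hydroxy-6-prenyl-3-[(triethylsilyl)oxy]-7-[(triisopropylsilyl)oxy]-2,3-dihydro-4H-chromen-4-one
Product: 28 (3R)-3,5-dihydroxy-3-(4-hydroxy-2-methoxy-3-prenylphenyl)-6-prenyl-7-[(triisopropylsilyl)oxy]-2,3-dihydro-4H-chromen-4-one
Conditions: HCl (1 M in MeOH), THF, 0 °C → rt
Reagents that add atoms: none
Why: Acid-catalysed transacetalisation to methanol removes the aryl methoxymethyl group, and methanolysis removes the triethylsilyl ether; the bulky aryl triisopropylsilyl ether should stay and keep O7 from adding to the C6 prenyl group under acid.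

Step 14
Reactants: 28 (3R)-3,5-dihydroxy-3-(4-hydroxy-2-methoxy-3-prenylphenyl)-6-prenyl-7-[(triisopropylsilyl)oxy]-2,3-dihydro-4H-chromen-4-one
Product: 29 (3R)-3,5,7-trihydroxy-3-(4-hydroxy-2-methoxy-3-prenylphenyl)-6-prenyl-2,3-dihydro-4H-chromen-4-one (CNP0157505.1)
Conditions: Bu4NF, AcOH, THF, 0 °C
Reagents that add atoms: none
Why: Fluoride cleaves the aryl silyl ether; the acetic acid buffer keeps the medium near neutral, so the α-ketol and the prenylated phenols are not exposed to base or strong acid.

## Compound list

1 | 4-bromo-3-methoxyphenol | COc1cc(O)ccc1Br | starting material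
2 | 1-bromo-2-methoxy-4-(methoxymethoxy)benzene | COCOc1ccc(Br)c(OC)c1 | intermediate
3 | prenyl bromide (1-bromo-3-methylbut-2-ene) | CC(C)=CCBr | starting material
4 | [3-bromo-2-methoxy-6-(methoxymethoxy)phenyl]lithium | COCOc1ccc(Br)c(OC)c1[Li] | intermediate
5 | 1-bromo-2-methoxy-4-(methoxymethoxy)-3-prenylbenzene | COCOc1ccc(Br)c(OC)c1CC=C(C)C | intermediate
6 | (S)-but-3-yn-2-ol | C[C@H](O)C#C | starting material
7 | Ar-magnesium bromide | COCOc1ccc([Mg]Br)c(OC)c1CC=C(C)C | intermediate
8 | (2S)-3-Ar-but-3-en-2-ol | C[C@H](O)C(=C)c1ccc(OCOC)c(CC=C(C)C)c1OC | intermediate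
9 | (1S)-1-[(2R)-2-Ar-oxiran-2-yl]ethan-1-ol | C[C@H](O)[C@@]1(c2ccc(OCOC)c(CC=C(C)C)c2OC)CO1 | intermediate
10 | 1-[(2R)-2-Ar-oxiran-2-yl]ethan-1-one | CC(=O)[C@@]1(c2ccc(OCOC)c(CC=C(C)C)c2OC)CO1 | intermediate
11 | diethyl oxalate | CCOC(=O)C(=O)OCC | starting material
12 | ethyl (2Z)-4-[(2R)-2-Ar-oxiran-2-yl]-2-hydroxy-4-oxobut-2-enoate (present as its lithium enolate) | CCOC(=O)/C(O)=C/C(=O)[C@@]1(c2ccc(OCOC)c(CC=C(C)C)c2OC)CO1 | intermediate
13 | ethyl (5R)-5-Ar-5-hydroxy-4-oxo-5,6-dihydro-4H-pyran-2-carboxylate | CCOC(=O)C1=CC(=O)[C@@](O)(c2ccc(OCOC)c(CC=C(C)C)c2OC)CO1 | intermediate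
14 | ethyl (5R)-5-Ar-4-oxo-5-[(triethylsilyl)oxy]-5,6-dihydro-4H-pyran-2-carboxylate | CCOC(=O)C1=CC(=O)[C@@](O[Si](CC)(CC)CC)(c2ccc(OCOC)c(CC=C(C)C)c2OC)CO1 | intermediate
15 | (5R)-5-Ar-4-oxo-5-[(triethylsilyl)oxy]-5,6-dihydro-4H-pyran-2-carboxylic acid | OC(=O)C1=CC(=O)[C@@](O[Si](CC)(CC)CC)(c2ccc(OCOC)c(CC=C(C)C)c2OC)CO1 | intermediate
16 | (5R)-5-Ar-4-oxo-5-[(triethylsilyl)oxy]-5,6-dihydro-4H-pyran-2-carbonyl chloride | ClC(=O)C1=CC(=O)[C@@](O[Si](CC)(CC)CC)(c2ccc(OCOC)c(CC=C(C)C)c2OC)CO1 | intermediate
17 | (5R)-5-Ar-2-(diazoacetyl)-5-[(triethylsilyl)oxy]-5,6-dihydro-4H-pyran-4-one | COc1c([C@@]2(O[Si](CC)(CC)CC)COC(C(=O)C=[N+]=[N-])=CC2=O)ccc(OCOC)c1CC=C(C)C | intermediate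
18 | 4-methylpent-3-enoic acid | CC(C)=CCC(=O)O | starting material
19 | methyl 4-methylpent-3-enoate | CC(C)=CCC(=O)OC | intermediate
20 | 1,1-dibromo-5-methylhex-4-en-2-one (present as its lithium enolate) | CC(C)=CCC(=O)C(Br)Br | intermediate
21 | lithium 5-methylhex-4-en-1-yn-1-olate | CC(C)=CCC#C[O-].[Li+] | intermediate
22 | triisopropyl[(5-methylhex-4-en-1-yn-1-yl)oxy]silane | CC(C)=CCC#CO[Si](C(C)C)(C(C)C)C(C)C | intermediate
23 | (5R)-5-Ar-2-(2-oxoethenyl)-5-[(triethylsilyl)oxy]-5,6-dihydro-4H-pyran-4-one (vinylketene) | COc1c([C@@]2(O[Si](CC)(CC)CC)COC(C=C=O)=CC2=O)ccc(OCOC)c1CC=C(C)C | intermediate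
24 | 4-{(5R)-5-Ar-4-oxo-5-[(triethylsilyl)oxy]-5,6-dihydro-4H-pyran-2-yl}-2-prenyl-3-[(triisopropylsilyl)oxy]cyclobut-2-en-1-one (mixture at the ring CH) | COc1c([C@@]2(O[Si](CC)(CC)CC)COC(C3C(=O)C(CC=C(C)C)=C3O[Si](C(C)C)(C(C)C)C(C)C)=CC2=O)ccc(OCOC)c1CC=C(C)C | intermediate
25 | (5R)-5-Ar-2-{(1E)-4-oxo-3-prenyl-2-[(triisopropylsilyl)oxy]buta-1,3-dien-1-yl}-5-[(triethylsilyl)oxy]-5,6-dihydro-4H-pyran-4-one (dienylketene) | COc1c([C@@]2(O[Si](CC)(CC)CC)COC(/C=C(O[Si](C(C)C)(C(C)C)C(C)C)\C(CC=C(C)C)=C=O)=CC2=O)ccc(OCOC)c1CC=C(C)C | intermediate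
26 | (3R)-3-Ar-6-prenyl-3-[(triethylsilyl)oxy]-7-[(triisopropylsilyl)oxy]-2,3-dihydro-4H-chromene-4,5(4aH)-dione (keto tautomer, mixture at C4a) | COc1c([C@@]2(O[Si](CC)(CC)CC)COC3=CC(O[Si](C(C)C)(C(C)C)C(C)C)=C(CC=C(C)C)C(=O)C3C2=O)ccc(OCOC)c1CC=C(C)C | intermediate
27 | (3R)-3-Ar-5-hydroxy-6-prenyl-3-[(triethylsilyl)oxy]-7-[(triisopropylsilyl)oxy]-2,3-dihydro-4H-chromen-4-one | COc1c([C@@]2(O[Si](CC)(CC)CC)COc3cc(O[Si](C(C)C)(C(C)C)C(C)C)c(CC=C(C)C)c(O)c3C2=O)ccc(OCOC)c1CC=C(C)C | intermediate
28 | (3R)-3,5-dihydroxy-3-(4-hydroxy-2-methoxy-3-prenylphenyl)-6-prenyl-7-[(triisopropylsilyl)oxy]-2,3-dihydro-4H-chromen-4-one | COc1c([C@@]2(O)COc3cc(O[Si](C(C)C)(C(C)C)C(C)C)c(CC=C(C)C)c(O)c3C2=O)ccc(O)c1CC=C(C)C | intermediate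
29 | (3R)-3,5,7-trihydroxy-3-(4-hydroxy-2-methoxy-3-prenylphenyl)-6-prenyl-2,3-dihydro-4H-chromen-4-one | COc1c([C@@]2(O)COc3cc(O)c(CC=C(C)C)c(O)c3C2=O)ccc(O)c1CC=C(C)C | target

## Step count and least certain steps

Total step count: 14. Longest linear sequence: 12 (steps 1 to 9, then 12, 13 and 14); steps 10 and 11 form the two-step side branch to 22.

**Step 12 (key step).**
- What may go wrong: the enone and the electron-rich arene absorb at the irradiation wavelength, so the excited enone may add to the ynol ether or the prenyl double bond, or the C4 ketone may cleave next to its quaternary α-carbon. The strongly absorbing product may screen the diazoketone, the product phenol may be acylated by ketene, and the cyclobutenone may be slow to open.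
- Fallback: make vinylketene 23 without light. Starting from 17, a silver-catalysed Wolff rearrangement in aqueous dioxane (PhCO2Ag, Et3N, dark) should give [(5R)-5-Ar-4-oxo-5-[(triethylsilyl)oxy]-5,6-dihydro-4H-pyran-2-yl]acetic acid F1. The chloroenamine of step 9 converts it to [(5R)-5-Ar-4-oxo-5-[(triethylsilyl)oxy]-5,6-dihydro-4H-pyran-2-yl]acetyl chloride F2. Dehydrochlorination of F2 with Et3N in the presence of 22 at 80 °C gives 23 thermally and rejoins the route at 27.

**Step 6.**
- What may go wrong: the epoxide opening by the stabilised enolate may be slow, may take place at the benzylic carbon (a five-membered furanone), or the tertiary alkoxide formed may undergo α-ketol rearrangement or retro-Claisen cleavage on warming.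
- Fallback: replace the epoxide by a primary bromide as the ring-closing electrophile. From 10, LiBr and AcOH in THF should open the epoxide at CH2 to (3S)-3-Ar-4-bromo-3-hydroxybutan-2-one F3. Et3SiOTf and 2,6-lutidine give (3S)-3-Ar-4-bromo-3-[(triethylsilyl)oxy]butan-2-one F4. Claisen condensation of F4 with 11 (LiN(SiMe3)2) is followed by 6-exo displacement of bromide by the enolate oxygen, which rejoins the route at 14 with the tertiary oxygen already protected.

**Step 9.**
- What may go wrong: the diazoalkane may add as a dipole to the electron-poor ring double bond of the acid chloride or of the product, and traces of acid may take off the silyl ether.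
- Fallback: diazo transfer instead of acylation. From 15 via 16, coupling with Me4Sn under BnPd(PPh3)2Cl catalysis should give (5R)-2-acetyl-5-Ar-5-[(triethylsilyl)oxy]-5,6-dihydro-4H-pyran-4-one F5. Its only enolisable position is trifluoroacetylated (LiN(SiMe3)2, CF3CO2CH2CF3) to 1-{(5R)-5-Ar-4-oxo-5-[(triethylsilyl)oxy]-5,6-dihydro-4H-pyran-2-yl}-4,4,4-trifluorobutane-1,3-dione F6. Detrifluoroacetylative diazo transfer (MsN3, Et3N, H2O, MeCN) then rejoins the route at 17.

**Step 4.**
- What may go wrong: the titanium Lewis acid may ionise the new epoxide at its electron-rich benzylic carbon, leading to rearrangement or solvolysis before isolation.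
- Fallback: form the epoxide by C–C bond formation under basic conditions. From Grignard reagent 7 (made from 5), acylation with purchased (S)-2-[(tert-butyldimethylsilyl)oxy]-N-methoxy-N-methylpropanamide gives (2S)-1-Ar-2-[(tert-butyldimethylsilyl)oxy]propan-1-one F7. Corey–Chaykovsky methylenation with dimethylsulfonium methylide, attacking anti to the silyloxy group (polar Felkin–Anh), should give tert-butyl{(1S)-1-[(2R)-2-Ar-oxiran-2-yl]ethoxy}dimethylsilane F8. Bu4NF then rejoins the route at 9; this path also bypasses step 3.

**Step 3.**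
- What may go wrong: the aryl Grignard reagent may be consumed by deprotonating the terminal alkyne C–H, and carbometalation by an ortho-substituted aryl group may be sluggish.
- Fallback: a cross-coupling in which the arene is the limiting partner. From 5, bromine–lithium exchange (n-BuLi, −78 °C) and B(OiPr)3 give Ar-boronic acid F9. From 6, Markovnikov hydrobromination (HBr, Et4NBr, CH2Cl2) gives (S)-3-bromobut-3-en-2-ol F10. Suzuki–Miyaura coupling of F9 and F10 (Pd(dppf)Cl2, K3PO4, THF/H2O) rejoins the route at 8.

**Step 13.**
- What may go wrong: acid may close a prenyl group onto a neighbouring phenol (chroman formation) or ionise the tertiary benzylic C3–OH, leading to dehydration toward the isoflavone.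
- Fallback: remove the acetal without Brønsted acid while C3 is still silylated. From 27, Me3SiOTf with 2,2'-bipyridyl in MeCN at 0 °C, then water, should exchange only the aryl acetal and give (3R)-5-hydroxy-3-(4-hydroxy-2-methoxy-3-prenylphenyl)-6-prenyl-3-[(triethylsilyl)oxy]-7-[(triisopropylsilyl)oxy]-2,3-dihydro-4H-chromen-4-one F11. Bu4NF with AcOH then removes both silyl groups and arrives directly at 29.

## Further compounds

F1 | step 12 | [(5R)-5-Ar-4-oxo-5-[(triethylsilyl)oxy]-5,6-dihydro-4H-pyran-2-yl]acetic acid | OC(=O)CC1=CC(=O)[C@@](O[Si](CC)(CC)CC)(c2ccc(OCOC)c(CC=C(C)C)c2OC)CO1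
F2 | step 12 | [(5R)-5-Ar-4-oxo-5-[(triethylsilyl)oxy]-5,6-dihydro-4H-pyran-2-yl]acetyl chloride | ClC(=O)CC1=CC(=O)[C@@](O[Si](CC)(CC)CC)(c2ccc(OCOC)c(CC=C(C)C)c2OC)CO1
F3 | step 6 | (3S)-3-Ar-4-bromo-3-hydroxybutan-2-one | CC(=O)[C@](O)(CBr)c1ccc(OCOC)c(CC=C(C)C)c1OC
F4 | step 6 | (3S)-3-Ar-4-bromo-3-[(triethylsilyl)oxy]butan-2-one | CC(=O)[C@](O[Si](CC)(CC)CC)(CBr)c1ccc(OCOC)c(CC=C(C)C)c1OC
F5 | step 9 | (5R)-2-acetyl-5-Ar-5-[(triethylsilyl)oxy]-5,6-dihydro-4H-pyran-4-one | CC(=O)C1=CC(=O)[C@@](O[Si](CC)(CC)CC)(c2ccc(OCOC)c(CC=C(C)C)c2OC)CO1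
F6 | step 9 | 1-{(5R)-5-Ar-4-oxo-5-[(triethylsilyl)oxy]-5,6-dihydro-4H-pyran-2-yl}-4,4,4-trifluorobutane-1,3-dione | O=C(CC(=O)C1=CC(=O)[C@@](O[Si](CC)(CC)CC)(c2ccc(OCOC)c(CC=C(C)C)c2OC)CO1)C(F)(F)F
F7 | step 4 | (2S)-1-Ar-2-[(tert-butyldimethylsilyl)oxy]propan-1-one | C[C@H](O[Si](C)(C)C(C)(C)C)C(=O)c1ccc(OCOC)c(CC=C(C)C)c1OC
F8 | step 4 | tert-butyl{(1S)-1-[(2R)-2-Ar-oxiran-2-yl]ethoxy}dimethylsilane | C[C@H](O[Si](C)(C)C(C)(C)C)[C@@]1(c2ccc(OCOC)c(CC=C(C)C)c2OC)CO1
F9 | step 3 | Ar-boronic acid | COCOc1ccc(B(O)O)c(OC)c1CC=C(C)C
F10 | step 3 | (S)-3-bromobut-3-en-2-ol | C[C@H](O)C(Br)=C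
F11 | step 13 | (3R)-5-hydroxy-3-(4-hydroxy-2-methoxy-3-prenylphenyl)-6-prenyl-3-[(triethylsilyl)oxy]-7-[(triisopropylsilyl)oxy]-2,3-dihydro-4H-chromen-4-one | COc1c([C@@]2(O[Si](CC)(CC)CC)COc3cc(O[Si](C(C)C)(C(C)C)C(C)C)c(CC=C(C)C)c(O)c3C2=O)ccc(O)c1CC=C(C)C
A1 | alternative 1 | (3R)-3,5-dihydroxy-3-[2-hydroxy-4-(methoxymethoxy)-3-prenylphenyl]-7-(methoxymethoxy)-6-prenyl-2,3-dihydro-4H-chromen-4-one | Oc1c([C@@]2(O)COc3cc(OCOC)c(CC=C(C)C)c(O)c3C2=O)ccc(OCOC)c1CC=C(C)C
A2 | alternative 1 | (3R)-3-hydroxy-7-(methoxymethoxy)-3-[4-(methoxymethoxy)-2-(2-methylbut-3-en-2-yloxy)phenyl]-5-(2-methylbut-3-en-2-yloxy)-2,3-dihydro-4H-chromen-4-one | C=CC(C)(C)Oc1c([C@@]2(O)COc3cc(OCOC)cc(OC(C)(C)C=C)c3C2=O)ccc(OCOC)c1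
A3 | alternative 2 | (3R)-3-hydroxy-3-Ar-5,7-bis(methoxymethoxy)-6-prenyl-2,3-dihydro-4H-chromen-4-one | COc1c([C@@]2(O)COc3cc(OCOC)c(CC=C(C)C)c(OCOC)c3C2=O)ccc(OCOC)c1CC=C(C)C
A4 | alternative 2 | 6-(2-Ar-2-oxoethoxy)-2,4-bis(methoxymethoxy)-3-prenylbenzaldehyde | COc1c(C(=O)COc2cc(OCOC)c(CC=C(C)C)c(OCOC)c2C=O)ccc(OCOC)c1CC=C(C)C
A5 | alternative 3 | (3R)-3-Ar-3,5,7-tris(methoxymethoxy)-6-prenyl-2,3-dihydro-4H-chromen-4-one | COc1c([C@@]2(OCOC)COc3cc(OCOC)c(CC=C(C)C)c(OCOC)c3C2=O)ccc(OCOC)c1CC=C(C)C
A6 | alternative 3 | 3,5-bis(methoxymethoxy)-4-prenyl-2-(trimethylsilyl)phenyl trifluoromethanesulfonate | C[Si](C)(C)c1c(OS(=O)(=O)C(F)(F)F)cc(OCOC)c(CC=C(C)C)c1OCOC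
A7 | alternative 3 | methyl (2R)-2-Ar-3-hydroxy-2-(methoxymethoxy)propanoate | COC(=O)[C@@](CO)(OCOC)c1ccc(OCOC)c(CC=C(C)C)c1OC
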